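Read eta at 4.0 min and theta at 12 min, and ask which holder of the substrate leads at each reading.

| setting | eta | theta |
|---|---|---|
| substrate | 0.10 M | 0.10 M |
| solid reagent | 0.110 M | 0.110 M |
| time | 4.0 min | 12 min |

    substrate + partner → single product (k1 = 0.055 /M/s)
    partner + single product → bis adduct (k2 = 0.024 /M/s)
    partner + bis adduct → tris adduct (k3 = 0.044 /M/s)
    solid reagent ⇌ partner, rate k4*(cs4 - [partner]) while solid is left; crystals form when [partner] > cs4 (cs4 = 0.088 M, k4 = 0.0039 /s)

* which of these there is most of at the end, counted by the substrate in it, eta (single product / substrate / tris adduct / bis adduct)
* which of these there is most of at the end, counted by the substrate in it, theta (single product / substrate / tris adduct / bis adduct)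
* the largest of these amounts at the end, in percent of the substrate charged, eta
* the largest of these amounts at the end, in percent of the substrate charged, theta

- given per volume of solution although it is solid: solid reagent
- at the start none of the solid reagent is in solution
- run time (eta): 4.0 min

Follow one dissolved partner molecule to its fork. It takes substrate or single product with odds of 2.29 (the selectivity factor, first step over second) times substrate over single product. Both arms see the same partner, so its concentration cancels from the odds. With a the fraction of substrate left, m the fraction held as single product and q = 0.436, the inverse factor, this gives m = (a^q − a)/(1 − q), however fast the solid dissolves. Set m equal to a and you get the crossing level, the substrate left when single product draws level with it: 45.2%.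

Now reckon the clock. Balance dissolution against the first step at the charged substrate: partner levels near 0.0365 M after a lag of 1.77 min, and substrate then decays pseudo-first-order. Reckoned at that level, dissolution takes about 9.13 min to pass the solid charge into solution, less than the 12 min of theta, so the theta figure is rough. My reckoning leaves 76.5% substrate in eta, above the crossing level, and 29.2% in theta, below it, where the formula gives single product 51.9%.

The forecast, holding that the partner “only creeps into solution”, names substrate at 75% for eta and single product at 51% for theta, each slightly below mine.

The simulation gives substrate at 74.4% in eta and single product at 51.5% in theta.

In theta at 12.0 min, the first step still takes partner 1.4 times as fast as the second. Substrate stands above the crossing level in eta and below it in theta.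

Take the neighbour, theta with 0.066 M of solid reagent: its substrate at 12.0 min, 48.7%, lies above the crossing level, so the formula puts substrate ahead and single product at 43.2%. The computed neighbour flask has substrate ahead and single product at 43.2%.

(Its constants are invented; the run is a simulation.)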